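Numbers refer to the compound list after the steps; TBS = tert-butyldimethylsilyl, PMB = 4-methoxybenzyl.

## Analysis of the target

Compound 36 is a germacrane: a ten-membered carbocycle C1–C10 with C14 (methyl on C10), C15 (methyl on C4) and an isopropyl group on C7 (C11 carrying C12 and C13); these locants are kept for every intermediate, open-chain ones included. It carries oxiranes across C1–C10 and C4–C5, an acetate on C6 and an angelate, (Z)-2-methylbut-2-enoate, on C8. The seven stereocenters are (1R,4S,5S,6R,7R,8S,10S): C6, C7 and C8 form a contiguous triad and the other four lie in the two oxiranes. In the flat ring drawing C6–OAc and the C7 isopropyl group are cis (this face is called β) and C8–O is trans to them (α). The C1–C10 oxirane has C2 and C9 cis and its oxygen on the β face, so it comes from a (Z)-olefin oxidised anti to C8–O; the C4–C5 oxirane has C3 and C6 trans, so it comes from an (E)-olefin, with its oxygen threo to C6–O. The trisubstituted oxiranes open easily under acid (a 4,5-oxirane beside a C1=C10 olefin cyclises across the ring), the angelate isomerises to the tiglate with base or nucleophiles, and the acetate can migrate to a free neighbouring hydroxyl. The difficulty is the medium ring: it has no rigid shape, yet a stereotriad, two oxirane faces and one (Z)- and one (E)-trisubstituted olefin must all be controlled. The strategy rests on C6 and C7: C6 is a carbinol allylic to C4=C5 (reading the oxirane as an olefin) and C7 carries a branch that can start as isopropenyl, so C6(OH)–C7–C11=C12 is the homoallylic alcohol that a [2,3]-Wittig shift leaves behind, and the ten-membered ring 28 can be contracted out of the thirteen-membered diallylic ether 25.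

## Retrosynthetic reasoning

36 ⇒ 33 + 34. The C8–O acyl bond is cut first, so that the isomerisation-prone angelate is attached in the last step, through the mixed anhydride 35 without a nucleophilic catalyst. The forward reaction has to acylate a hindered secondary alcohol without touching two oxiranes and the acetate.

33 ⇒ 32 ⇒ 31. After the silyl ether is put back on C8, the two C–O bonds of the C1–C10 oxirane are cut to the (Z)-olefin of 31. The oxirane oxygen and C8–O lie on opposite ring faces, so oxygen delivery from a metal bound to a free C8 hydroxyl would give the wrong face. The olefin is therefore oxidised with a neutral, non-directed oxidant while C8 still carries its bulky silyl ether, which screens the α face.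

31 ⇒ 30 ⇒ 29. Removing the acetate frees C6–OH, and the C4–C5 oxirane is cut to the (E)-olefin of 29. This order is chosen because C6–OH is allylic to C4=C5 and can deliver the oxidant; allylic 1,3-strain with C15 fixes the conformer that gives the threo oxirane. The directing hydroxyl is only capped afterwards.

29 ⇒ 28. The isopropyl group is traced to isopropenyl. A 1,1-disubstituted olefin can be hydrogenated beside the two trisubstituted ring olefins, and the isopropenyl group is what the sigmatropic step produces.

28 ⇒ 25 (key disconnection). The ring bond C6–C7 is cut and O is joined to C12. This converts the carbocycle with two new stereocenters into a thirteen-membered ether that has only the C8 stereocenter and three olefins of fixed geometry. Cutting here and not at another ring bond means the ring closure is transannular, not end-to-end. It also lets the (Z)-C7=C11 geometry and C8 control C6 and C7 through a five-membered transition state.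

25 ⇒ 23 ⇒ 22 ⇒ 20 ⇒ 19. The ether is opened at O–C6 to the chloro alcohol 23. The leaving group is put on C12 and the alkoxide on C6 so that the alkoxide is far from the C8 silyl ether. The chloride 22 comes from the allylic alcohol 20, and this from the (Z)-enoate 19.

19 ⇒ 16 + 17. The C7=C11 olefin is cut to the α-silyloxy aldehyde 16 and the phosphonate 17. A Still–Gennari olefination is the dependable way to a (Z)-trisubstituted enoate, and it places C12 cis to C8, which the key step needs.

16 ⇒ 15 ⇒ 14 ⇒ 13 ⇒ 10 + 11. The C9–C10 bond is cut between the alkenyllithium 12 (from the iodide 10) and the terminal carbon of the oxirane 11. C8 then comes from the chiral pool with its oxygen free to be silylated, and no auxiliary and no protecting-group exchange at C8 is needed. The PMB ether on C7 is orthogonal to both silyl ethers.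

10 ⇒ 9 ⇒ 8 ⇒ 3 + 4 and 3 ⇒ 2 ⇒ 1. The C1=C10 olefin is cut to the aldehyde 3 and the two-carbon phosphonium salt 4. The α-iodo ylide 7 gives the (Z)-alkenyl iodide, and the geometry is carried with retention into the 1(10)Z olefin. Aldehyde 3 is what remains of 1 after its electron-rich terminal olefin is cleaved; the (E)-C4=C5 olefin is bought with 1.

## Alternatives that were turned down

Alternative 1: The disconnection is the C2–C3 ring bond. An open chain with a phenyl sulfone on allylic C2 and a chloride on allylic C3 would be deprotonated with KN(SiMe3)2, and the sulfonyl carbanion would displace the chloride to give the cyclodecadiene A1 as C2 epimers; the sulfone is removed later.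
- For: sulfone carbanion alkylation is dependable. Both ring olefins and the whole C6–C7–C8 triad are in place before the ring closes, so the closure creates no stereocenter that survives. On predictability of the ring-forming step it is stronger than the route chosen.
- Against: the triad has to be built in the open chain by separate asymmetric C–C bond formations with two differentiated oxygen protecting groups, which costs more steps than the single chiral-pool stereocenter of 25. The closure joins two allylic termini, so SN2' attack and oligomers compete. The sulfone must then be cut out reductively at a position allylic to the (Z)-C1=C10 olefin, where allyl radical or anion intermediates can move or isomerise that olefin.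
- Comparison: the ring contraction forms the ring and two stereocenters in one step and leaves no activating group to remove.

Alternative 2: The disconnection is C9–C10. A C8 methyl ketone (C9 as its methyl) would be turned into its enolate by NaOt-Bu and coupled under Pd2(dba)3 and a bulky biaryl phosphine with a (Z)-alkenyl iodide at C10, to give the cyclodecadienone A2.
- For: oxidative addition and reductive elimination keep the alkenyl geometry, so 1(10)Z is as secure as in the route chosen, and the coupling partners are simple.
- Against: the ketone has an enolisable C7–H on its other side and a silyloxy group on C6, β to the carbonyl, so the alkoxide base can scramble C7 and eliminate the C6 oxygen. The product is a β,γ-unsaturated ketone that can drift into conjugation under the same base. Closure of a ten-membered ring by this coupling has little support. C8 would have to be set afterwards by reducing A2 in a flexible ring.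
- Comparison: the chosen route brings C8 in from the chiral pool at the outset and uses it to control C7, at the price of more protecting-group steps.

Alternative 3: The disconnection is C5–C6 together with C4–CH3. An aldehyde at C6 and a terminal alkyne (C5) would be coupled with Ni(cod)2 and a trialkylphosphine while Me2Zn transfers methyl to C4, to give the allylic alcohol A3.
- For: the ring, the C5–C6 bond, the C15 methyl and the (E)-olefin (syn addition across the alkyne) come in one mild, non-basic step. On step economy at the ring-forming stage and on functional-group tolerance it is at least equal to the route chosen.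
- Against: C6 is created by addition to an aldehyde with only the α-stereocenter C7 to guide it, and in a macrocyclic transition state that preference is not dependable. The α-branched aldehyde can epimerise at C7. For a ring of only ten atoms the endocyclic (E)-olefin is strained, so the exocyclic insertion mode or plain reductive coupling may take over. C7 and C8 must both be installed beforehand in the chain.
- Comparison: the ring contraction offers a closed five-membered transition state in which C6 and C7 are formed together and are tied to the olefin geometry and to C8.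

Key step: step 15

Assumption: (S)-4-methoxybenzyl glycidyl ether 11 is taken as a purchasable single enantiomer.

## Steps

Step 1
Reactants: 1 geranyl acetate
Product: 2 (2E)-5-(3,3-dimethyloxiran-2-yl)-3-methylpent-2-en-1-yl acetate (racemic at the oxirane carbon)
Conditions: mCPBA, NaHCO3, CH2Cl2, 0 °C
Reagents that add atoms: 3-chloroperoxybenzoic acid, OOC(=O)c1cccc(Cl)c1
Why: Prilezhaev epoxidation; the terminal olefin is the more electron-rich one because the other is deactivated by the allylic acetate, so it reacts first. The new stereocenter does not matter, as it is cleaved in step 2.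

Step 2
Reactants: 2 (2E)-5-(3,3-dimethyloxiran-2-yl)-3-methylpent-2-en-1-yl acetate
Product: 3 (2E)-3-methyl-6-oxohex-2-en-1-yl acetate
Conditions: H5IO6, THF/Et2O, 0 °C
Reagents that add atoms: none
Why: Periodic acid opens the oxirane to the glycol and cleaves it (Malaprade-type glycol cleavage) to the C1 aldehyde and acetone; the acetate and the (E)-C4=C5 olefin are not affected.

Step 3
Reactants: 3 (2E)-3-methyl-6-oxohex-2-en-1-yl acetate; 4 ethyltriphenylphosphonium iodide
Product: 8 (2E,6Z)-7-iodo-3-methylocta-2,6-dien-1-yl acetate, via ethylidenetriphenylphosphorane 5 (not isolated), via (1-iodoethyl)triphenylphosphonium iodide 6 (not isolated), via (1-iodoethylidene)triphenylphosphorane 7 (not isolated)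
Conditions: 4, n-BuLi, THF, 0 °C; I2, −78 °C; NaN(SiMe3)2, −20 °C; then 3, −78 → −20 °C
Reagents that add atoms: iodine, II
Why: Stork–Zhao-type Wittig olefination: the α-iodo ylide 7 reacts with the aldehyde under kinetic control to give the (Z)-α-iodoalkene, iodine cis to the C2 chain. This geometry becomes 1(10)Z when iodine is replaced with retention in step 6; the acetate tolerates the cold ylide.

Step 4
Reactants: 8 (2E,6Z)-7-iodo-3-methylocta-2,6-dien-1-yl acetate
Product: 9 (2E,6Z)-7-iodo-3-methylocta-2,6-dien-1-ol
Conditions: K2CO3 (cat.), MeOH, rt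
Reagents that add atoms: none
Why: Base-catalysed transesterification removes the acetate, which would not survive the organolithium of step 6; the alkenyl iodide is inert.

Step 5
Reactants: 9 (2E,6Z)-7-iodo-3-methylocta-2,6-dien-1-ol
Product: 10 tert-butyl{[(2E,6Z)-7-iodo-3-methylocta-2,6-dien-1-yl]oxy}dimethylsilane
Conditions: TBSCl, imidazole, DMF, rt
Reagents that add atoms: tert-butyldimethylsilyl chloride, CC(C)(C)[Si](C)(C)Cl
Why: Standard silylation of a primary allylic alcohol; the primary TBS ether on C6 is stable to organolithiums, hydride and mild oxidants and can later be removed beside a secondary TBS ether.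

Step 6
Reactants: 10 tert-butyl{[(2E,6Z)-7-iodo-3-methylocta-2,6-dien-1-yl]oxy}dimethylsilane; 11 (S)-2-{[(4-methoxybenzyl)oxy]methyl}oxirane
Product: 13 (2S,4Z,8E)-10-[(tert-butyldimethylsilyl)oxy]-1-[(4-methoxybenzyl)oxy]-4,8-dimethyldeca-4,8-dien-2-ol, via C10 alkenyllithium 12 (not isolated)
Conditions: t-BuLi (2 equiv), Et2O, −78 °C; then 11, BF3·OEt2, THF, −78 °C
Reagents that add atoms: none
Why: Iodine–lithium exchange gives the configurationally stable alkenyllithium 12 with retention. The BF3-activated opening of the monosubstituted oxirane at its CH2 terminus forms C9–C10 and does not touch the stereocenter of 11, so C8 is (S) from the chiral pool and C9 is cis to C2.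

Step 7
Reactants: 13 (2S,4Z,8E)-10-[(tert-butyldimethylsilyl)oxy]-1-[(4-methoxybenzyl)oxy]-4,8-dimethyldeca-4,8-dien-2-ol
Product: 14 (2S,4Z,8E)-2,10-bis[(tert-butyldimethylsilyl)oxy]-1-[(4-methoxybenzyl)oxy]-4,8-dimethyldeca-4,8-diene
Conditions: TBSOTf, 2,6-lutidine, CH2Cl2, −78 → 0 °C
Reagents that add atoms: tert-butyldimethylsilyl trifluoromethanesulfonate, CC(C)(C)[Si](C)(C)OS(=O)(=O)C(F)(F)F
Why: Silylation of the secondary C8 alcohol with the silyl triflate; the silyl ether has no acidic benzylic or allylic O–CH2 protons, so it is compatible with the alkyllithium of the key step, and its bulk is used there and in step 19.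

Step 8
Reactants: 14 (2S,4Z,8E)-2,10-bis[(tert-butyldimethylsilyl)oxy]-1-[(4-methoxybenzyl)oxy]-4,8-dimethyldeca-4,8-diene
Product: 15 (2S,4Z,8E)-2,10-bis[(tert-butyldimethylsilyl)oxy]-4,8-dimethyldeca-4,8-dien-1-ol
Conditions: DDQ, CH2Cl2/pH 7 buffer, 0 °C
Reagents that add atoms: none
Why: Oxidative cleavage of the PMB ether through the benzylic oxocarbenium ion; silyl ethers and isolated trisubstituted olefins are unaffected, and the neutral medium prevents silyl migration from C8 to C7.

Step 9
Reactants: 15 (2S,4Z,8E)-2,10-bis[(tert-butyldimethylsilyl)oxy]-4,8-dimethyldeca-4,8-dien-1-ol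
Product: 16 (2S,4Z,8E)-2,10-bis[(tert-butyldimethylsilyl)oxy]-4,8-dimethyldeca-4,8-dienal
Conditions: Dess–Martin periodinane, NaHCO3, CH2Cl2, 0 °C → rt
Reagents that add atoms: none
Why: Dess–Martin oxidation under buffered, non-basic conditions gives the α-silyloxy aldehyde without epimerising C8; the aldehyde is used directly.

Step 10
Reactants: 16 (2S,4Z,8E)-2,10-bis[(tert-butyldimethylsilyl)oxy]-4,8-dimethyldeca-4,8-dienal; 17 methyl 2-[bis(2,2,2-trifluoroethoxy)phosphoryl]propanoate
Product: 19 methyl (2Z,4S,6Z,10E)-4,12-bis[(tert-butyldimethylsilyl)oxy]-2,6,10-trimethyldodeca-2,6,10-trienoate, via potassium phosphonate carbanion 18 (not isolated)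
Conditions: 17, KN(SiMe3)2, 18-crown-6, THF, −78 °C; then 16
Reagents that add atoms: none
Why: Still–Gennari olefination: the electron-poor phosphonate eliminates fast from the kinetic adduct and gives the (Z)-trisubstituted enoate, so that C12 is cis to C8. The preformed, weakly basic anion at −78 °C leaves the α-stereocenter intact.

Step 11
Reactants: 19 methyl (2Z,4S,6Z,10E)-4,12-bis[(tert-butyldimethylsilyl)oxy]-2,6,10-trimethyldodeca-2,6,10-trienoate
Product: 20 (2Z,4S,6Z,10E)-4,12-bis[(tert-butyldimethylsilyl)oxy]-2,6,10-trimethyldodeca-2,6,10-trien-1-ol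
Conditions: i-Bu2AlH, CH2Cl2, −78 °C
Reagents that add atoms: none
Why: 1,2-Reduction of the enoate to the (Z)-allylic alcohol; the C8 oxygen is silylated, so no butenolide can form.

Step 12
Reactants: 20 (2Z,4S,6Z,10E)-4,12-bis[(tert-butyldimethylsilyl)oxy]-2,6,10-trimethyldodeca-2,6,10-trien-1-ol
Product: 22 (2E,6Z,9S,10Z)-1,9-bis[(tert-butyldimethylsilyl)oxy]-12-chloro-3,7,11-trimethyldodeca-2,6,10-triene, via C12 methanesulfonate 21 (not isolated)
Conditions: MsCl, LiCl, 2,4,6-collidine, DMF, 0 °C
Reagents that add atoms: methanesulfonyl chloride, CS(=O)(=O)Cl (mesyl group of 21 only); lithium chloride, [Li+].[Cl-]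
Why: Mesylation and SN2 displacement by chloride in the same flask; the primary allylic position reacts without transposition and the cold, buffered medium keeps both silyl ethers.

Step 13
Reactants: 22 (2E,6Z,9S,10Z)-1,9-bis[(tert-butyldimethylsilyl)oxy]-12-chloro-3,7,11-trimethyldodeca-2,6,10-triene
Product: 23 (2E,6Z,9S,10Z)-9-[(tert-butyldimethylsilyl)oxy]-12-chloro-3,7,11-trimethyldodeca-2,6,10-trien-1-ol
Conditions: HF·pyridine, pyridine, THF, 0 °C
Reagents that add atoms: none
Why: Selective desilylation: the unhindered primary allylic silyl ether on C6 is cleaved much faster than the secondary one on C8, which is flanked by C7 and C9; the allylic chloride is stable in this non-nucleophilic medium.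

Step 14
Reactants: 23 (2E,6Z,9S,10Z)-9-[(tert-butyldimethylsilyl)oxy]-12-chloro-3,7,11-trimethyldodeca-2,6,10-trien-1-ol
Product: 25 (3Z,5S,7Z,11E)-5-[(tert-butyldimethylsilyl)oxy]-3,7,11-trimethyl-1-oxacyclotrideca-3,7,11-triene, via sodium alkoxide 24 (not isolated)
Conditions: NaH, THF, slow addition (0.002 M), 50 °C
Reagents that add atoms: none
Why: Intramolecular Williamson etherification at the primary allylic chloride under high dilution; three olefins of fixed geometry cut down the conformational freedom of the chain. The alkoxide sits on C6, far from the C8 silyl ether, so silyl migration is not expected.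

Step 15
Reactants: 25 (3Z,5S,7Z,11E)-5-[(tert-butyldimethylsilyl)oxy]-3,7,11-trimethyl-1-oxacyclotrideca-3,7,11-triene
Product: 28 (1S,2E,6Z,9S,10S)-9-[(tert-butyldimethylsilyl)oxy]-3,7-dimethyl-10-(prop-1-en-2-yl)cyclodeca-2,6-dien-1-ol, via C6-lithio ether 26 (not isolated), via lithium alkoxide 27 (not isolated)
Conditions: n-BuLi, THF, −78 → −20 °C; then H2O
Reagents that add atoms: none
Why: n-BuLi removes a proton from the C6 methylene, which is allylic, α to oxygen and unhindered, to give the α-alkoxy allyllithium 26; C6 then bonds to C7 in a concerted, suprafacial [2,3]-shift through a five-membered envelope (C6, O, C12, C11, C7) while O–C12 breaks, leaving the alkoxide 27 with the C11=C12 isopropenyl group. This is the known [2,3]-Wittig ring contraction of thirteen-membered diallylic ethers to cyclodeca-1,5-dienols. The ten-membered ring closes by transannular bond formation between C6 and C7, the two ring atoms that flank the O–C12–C11 bridge, so no chain ends have to find each other. C6 relative to C7 is set by the (Z)-C7=C11 geometry with the C5 alkenyl group in the exo position of the envelope, which gives the syn-type adduct (hydroxyl and the C8 branch on the same side when C5–C6–C7–C11 is drawn zigzag), that is C6–OH and isopropenyl cis on the ring. C7 relative to C8 is set by allylic 1,3-strain with the cis C12 methylene: C8–H is held in the olefin plane, C9 with the tether that carries C6 lies on one face and the silyloxy group on the other, so C6 arrives anti to the silyl ether and the isopropenyl group ends up trans to C8–O. The step needs lithiation at C6 and not at C12 (C12–H is flanked by the C11 methyl and its shift would have to end at the fully substituted C4) or at C8 (its C–H lies in the olefin plane and is not activated). It also needs the [2,3]-path to win over the [1,2]-path, which low temperature secures. The 1(10)Z and 4E olefins were fixed in the chain and are not part of the reorganising array.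

Step 16
Reactants: 28 (1S,2E,6Z,9S,10S)-9-[(tert-butyldimethylsilyl)oxy]-3,7-dimethyl-10-(prop-1-en-2-yl)cyclodeca-2,6-dien-1-ol
Product: 29 (1S,2E,6Z,9S,10S)-9-[(tert-butyldimethylsilyl)oxy]-3,7-dimethyl-10-(propan-2-yl)cyclodeca-2,6-dien-1-ol
Conditions: H2 (1 atm), RhCl(PPh3)3 (cat.), toluene, rt
Reagents that add atoms: none
Why: Homogeneous hydrogenation with RhCl(PPh3)3 reduces the 1,1-disubstituted olefin and leaves the two trisubstituted ring olefins, which bind the rhodium centre far less well; no stereocenter is formed.

Step 17
Reactants: 29 (1S,2E,6Z,9S,10S)-9-[(tert-butyldimethylsilyl)oxy]-3,7-dimethyl-10-(propan-2-yl)cyclodeca-2,6-dien-1-ol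
Product: 30 (1(10)Z,4S,5S,6R,7S,8S)-8-[(tert-butyldimethylsilyl)oxy]-4,5-epoxygermacr-1(10)-en-6-ol
Conditions: VO(acac)2 (cat.), t-BuOOH, CH2Cl2, 0 °C
Reagents that add atoms: tert-butyl hydroperoxide, CC(C)(C)OO
Why: Hydroxyl-directed epoxidation of the allylic alcohol: C15 is cis to C6 on the (E)-olefin, so allylic 1,3-strain keeps C6–H in the olefin plane and C6–O on the outer face, where the vanadium-bound peroxide delivers oxygen to give the threo (4S,5S) oxirane. The C1=C10 olefin has no free hydroxyl near it (C8 is silylated) and reacts much more slowly.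

Step 18
Reactants: 30 (1(10)Z,4S,5S,6R,7S,8S)-8-[(tert-butyldimethylsilyl)oxy]-4,5-epoxygermacr-1(10)-en-6-ol
Product: 31 (1(10)Z,4S,5S,6R,7S,8S)-8-[(tert-butyldimethylsilyl)oxy]-4,5-epoxygermacr-1(10)-en-6-yl acetate
Conditions: Ac2O, pyridine, DMAP (cat.), CH2Cl2, 0 °C → rt
Reagents that add atoms: acetic anhydride, CC(=O)OC(C)=O
Why: Acetylation of the secondary alcohol under basic, non-acidic conditions, which the oxirane and the remaining olefin tolerate.

Step 19
Reactants: 31 (1(10)Z,4S,5S,6R,7S,8S)-8-[(tert-butyldimethylsilyl)oxy]-4,5-epoxygermacr-1(10)-en-6-yl acetate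
Product: 32 (1R,4S,5S,6R,7S,8S,10S)-8-[(tert-butyldimethylsilyl)oxy]-1,10:4,5-diepoxygermacran-6-yl acetate
Conditions: dimethyldioxirane, acetone, −20 → 0 °C
Reagents that add atoms: dimethyldioxirane, CC1(C)OO1
Why: Epoxidation with a neutral dioxirane: the (Z)-olefin lies roughly in the mean ring plane and the bulky C8 silyloxy group sits on its α face next to C9, so the oxidant should add from the β face, anti to C8–O, to give the (1R,10S) oxirane. Neutral conditions avoid acid-triggered attack of the olefin on the 4,5-oxirane across the ring. A vanadium epoxidation directed by a free C8 hydroxyl is not used, because it would deliver oxygen syn to C8–O.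

Step 20
Reactants: 32 (1R,4S,5S,6R,7S,8S,10S)-8-[(tert-butyldimethylsilyl)oxy]-1,10:4,5-diepoxygermacran-6-yl acetate
Product: 33 (1R,4S,5S,6R,7R,8S,10S)-8-hydroxy-1,10:4,5-diepoxygermacran-6-yl acetate
Conditions: Bu4NF, AcOH, THF, 0 °C → rt
Reagents that add atoms: none
Why: Fluoride-induced desilylation; buffering with acetic acid keeps the medium near neutral, so the acetate should not migrate from C6 to C8 and the oxiranes should not be opened.

Step 21
Reactants: 33 (1R,4S,5S,6R,7R,8S,10S)-8-hydroxy-1,10:4,5-diepoxygermacran-6-yl acetate; 34 angelic acid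
Product: 36 (1R,4S,5S,6R,7R,8S,10S)-6-acetoxy-1,10:4,5-diepoxygermacran-8-yl (Z)-2-methylbut-2-enoate, via angelic 2,4,6-trichlorobenzoic anhydride 35 (not isolated)
Conditions: 34, 2,4,6-Cl3C6H2COCl, Et3N, toluene, rt; filter; then 33, 75 °C
Reagents that add atoms: 2,4,6-trichlorobenzoyl chloride, O=C(Cl)c1c(Cl)cc(Cl)cc1Cl (aroyl part of 35 only)
Why: Yamaguchi-type esterification through the mixed anhydride 35, which acylates hindered secondary alcohols at its unhindered angeloyl carbonyl. No nucleophilic catalyst or strong base is present, so the (Z)-olefin of the angelate should not isomerise, and removal of the ammonium chloride before heating protects the oxiranes.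

## Compound list

1 | geranyl acetate | CC(C)=CCC/C(C)=C/COC(C)=O | starting material
2 | (2E)-5-(3,3-dimethyloxiran-2-yl)-3-methylpent-2-en-1-yl acetate (racemic) | CC(=O)OC/C=C(C)/CCC1OC1(C)C | intermediate
3 | (2E)-3-methyl-6-oxohex-2-en-1-yl acetate | CC(=O)OC/C=C(C)/CCC=O | intermediate
4 | ethyltriphenylphosphonium iodide | CC[P+](c1ccccc1)(c1ccccc1)c1ccccc1.[I-] | starting material
5 | ethylidenetriphenylphosphorane | CC=P(c1ccccc1)(c1ccccc1)c1ccccc1 | intermediate
6 | (1-iodoethyl)triphenylphosphonium iodide (racemic) | CC(I)[P+](c1ccccc1)(c1ccccc1)c1ccccc1.[I-] | intermediate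
7 | (1-iodoethylidene)triphenylphosphorane | CC(I)=P(c1ccccc1)(c1ccccc1)c1ccccc1 | intermediate
8 | (2E,6Z)-7-iodo-3-methylocta-2,6-dien-1-yl acetate | CC(=O)OC/C=C(C)/CC/C=C(/C)I | intermediate
9 | (2E,6Z)-7-iodo-3-methylocta-2,6-dien-1-ol | OC/C=C(C)/CC/C=C(/C)I | intermediate
10 | tert-butyl{[(2E,6Z)-7-iodo-3-methylocta-2,6-dien-1-yl]oxy}dimethylsilane | CC(C)(C)[Si](C)(C)OC/C=C(C)/CC/C=C(/C)I | intermediate
11 | (S)-2-{[(4-methoxybenzyl)oxy]methyl}oxirane | COc1ccc(COC[C@@H]2CO2)cc1 | starting material
12 | C10 alkenyllithium from 10 (lithium in place of iodine, geometry retained) | CC(C)(C)[Si](C)(C)OC/C=C(C)/CC/C=C(/C)[Li] | intermediate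
13 | (2S,4Z,8E)-10-[(tert-butyldimethylsilyl)oxy]-1-[(4-methoxybenzyl)oxy]-4,8-dimethyldeca-4,8-dien-2-ol | COc1ccc(COC[C@@H](O)C/C(C)=C\CC/C(C)=C/CO[Si](C)(C)C(C)(C)C)cc1 | intermediate
14 | (2S,4Z,8E)-2,10-bis[(tert-butyldimethylsilyl)oxy]-1-[(4-methoxybenzyl)oxy]-4,8-dimethyldeca-4,8-diene | COc1ccc(COC[C@@H](O[Si](C)(C)C(C)(C)C)C/C(C)=C\CC/C(C)=C/CO[Si](C)(C)C(C)(C)C)cc1 | intermediate
15 | (2S,4Z,8E)-2,10-bis[(tert-butyldimethylsilyl)oxy]-4,8-dimethyldeca-4,8-dien-1-ol | OC[C@@H](O[Si](C)(C)C(C)(C)C)C/C(C)=C\CC/C(C)=C/CO[Si](C)(C)C(C)(C)C | intermediate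
16 | (2S,4Z,8E)-2,10-bis[(tert-butyldimethylsilyl)oxy]-4,8-dimethyldeca-4,8-dienal | O=C[C@@H](O[Si](C)(C)C(C)(C)C)C/C(C)=C\CC/C(C)=C/CO[Si](C)(C)C(C)(C)C | intermediate
17 | methyl 2-[bis(2,2,2-trifluoroethoxy)phosphoryl]propanoate | COC(=O)C(C)P(=O)(OCC(F)(F)F)OCC(F)(F)F | starting material
18 | potassium salt of the carbanion of 17 | COC(=O)[C-](C)P(=O)(OCC(F)(F)F)OCC(F)(F)F.[K+] | intermediate
19 | methyl (2Z,4S,6Z,10E)-4,12-bis[(tert-butyldimethylsilyl)oxy]-2,6,10-trimethyldodeca-2,6,10-trienoate | COC(=O)/C(C)=C\[C@@H](O[Si](C)(C)C(C)(C)C)C/C(C)=C\CC/C(C)=C/CO[Si](C)(C)C(C)(C)C | intermediate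
20 | (2Z,4S,6Z,10E)-4,12-bis[(tert-butyldimethylsilyl)oxy]-2,6,10-trimethyldodeca-2,6,10-trien-1-ol | OC/C(C)=C\[C@@H](O[Si](C)(C)C(C)(C)C)C/C(C)=C\CC/C(C)=C/CO[Si](C)(C)C(C)(C)C | intermediate
21 | C12 methanesulfonate of 20 | CS(=O)(=O)OC/C(C)=C\[C@@H](O[Si](C)(C)C(C)(C)C)C/C(C)=C\CC/C(C)=C/CO[Si](C)(C)C(C)(C)C | intermediate
22 | (2E,6Z,9S,10Z)-1,9-bis[(tert-butyldimethylsilyl)oxy]-12-chloro-3,7,11-trimethyldodeca-2,6,10-triene | ClC/C(C)=C\[C@@H](O[Si](C)(C)C(C)(C)C)C/C(C)=C\CC/C(C)=C/CO[Si](C)(C)C(C)(C)C | intermediate
23 | (2E,6Z,9S,10Z)-9-[(tert-butyldimethylsilyl)oxy]-12-chloro-3,7,11-trimethyldodeca-2,6,10-trien-1-ol | ClC/C(C)=C\[C@@H](O[Si](C)(C)C(C)(C)C)C/C(C)=C\CC/C(C)=C/CO | intermediate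
24 | sodium alkoxide of 23 | ClC/C(C)=C\[C@@H](O[Si](C)(C)C(C)(C)C)C/C(C)=C\CC/C(C)=C/C[O-].[Na+] | intermediate
25 | (3Z,5S,7Z,11E)-5-[(tert-butyldimethylsilyl)oxy]-3,7,11-trimethyl-1-oxacyclotrideca-3,7,11-triene | O1C/C=C(C)/CC/C=C(C)\C[C@H](O[Si](C)(C)C(C)(C)C)/C=C(C)\C1 | intermediate
26 | C6-lithio derivative of 25 (configuration at C6 not defined) | [Li]C1/C=C(C)/CC/C=C(C)\C[C@H](O[Si](C)(C)C(C)(C)C)/C=C(C)\CO1 | intermediate
27 | lithium alkoxide of 28 | CC(C)(C)[Si](C)(C)O[C@H]1C/C(C)=C\CC/C(C)=C/[C@H](O[Li])[C@@H]1C(C)=C | intermediate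
28 | (1S,2E,6Z,9S,10S)-9-[(tert-butyldimethylsilyl)oxy]-3,7-dimethyl-10-(prop-1-en-2-yl)cyclodeca-2,6-dien-1-ol (germacrane locants 6S,7S,8S) | CC(C)(C)[Si](C)(C)O[C@H]1C/C(C)=C\CC/C(C)=C/[C@H](O)[C@@H]1C(C)=C | intermediate
29 | (1S,2E,6Z,9S,10S)-9-[(tert-butyldimethylsilyl)oxy]-3,7-dimethyl-10-(propan-2-yl)cyclodeca-2,6-dien-1-ol | CC(C)(C)[Si](C)(C)O[C@H]1C/C(C)=C\CC/C(C)=C/[C@H](O)[C@@H]1C(C)C | intermediate
30 | (1(10)Z,4S,5S,6R,7S,8S)-8-[(tert-butyldimethylsilyl)oxy]-4,5-epoxygermacr-1(10)-en-6-ol | CC(C)(C)[Si](C)(C)O[C@H]1C/C(C)=C\CC[C@]2(C)O[C@H]2[C@H](O)[C@@H]1C(C)C | intermediate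
31 | (1(10)Z,4S,5S,6R,7S,8S)-8-[(tert-butyldimethylsilyl)oxy]-4,5-epoxygermacr-1(10)-en-6-yl acetate | CC(C)(C)[Si](C)(C)O[C@H]1C/C(C)=C\CC[C@]2(C)O[C@H]2[C@H](OC(C)=O)[C@@H]1C(C)C | intermediate
32 | (1R,4S,5S,6R,7S,8S,10S)-8-[(tert-butyldimethylsilyl)oxy]-1,10:4,5-diepoxygermacran-6-yl acetate | CC(C)(C)[Si](C)(C)O[C@H]1C[C@]2(C)O[C@@H]2CC[C@]2(C)O[C@H]2[C@H](OC(C)=O)[C@@H]1C(C)C | intermediate
33 | (1R,4S,5S,6R,7R,8S,10S)-8-hydroxy-1,10:4,5-diepoxygermacran-6-yl acetate | O[C@H]1C[C@]2(C)O[C@@H]2CC[C@]2(C)O[C@H]2[C@H](OC(C)=O)[C@@H]1C(C)C | intermediate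
34 | angelic acid, (Z)-2-methylbut-2-enoic acid | C/C=C(/C)C(O)=O | starting material
35 | angelic 2,4,6-trichlorobenzoic anhydride | C/C=C(/C)C(=O)OC(=O)c1c(Cl)cc(Cl)cc1Cl | intermediate
36 | (1R,4S,5S,6R,7R,8S,10S)-6-acetoxy-1,10:4,5-diepoxygermacran-8-yl (Z)-2-methylbut-2-enoate | C/C=C(/C)C(=O)O[C@H]1C[C@]2(C)O[C@@H]2CC[C@]2(C)O[C@H]2[C@H](OC(C)=O)[C@@H]1C(C)C | target

## Step count and least certain steps

Total: 21 steps. Longest linear sequence: 21 steps, from 1; compounds 4, 11, 17 and 34 are bought.

**Step 15 (key step).** Most likely to go wrong: lithiation at C12 or C8 in competition with C6, or loss of the syn-type and facial selectivity because the ring distorts the envelope transition state; on warming a [1,2]-shift can also compete. Fallback, setting out from 22 and coming back at 28: the same C6–C7 bond is formed by an intramolecular allylstannane addition in place of the sigmatropic shift. Chloride 22 is displaced with Bu3SnLi (THF, −78 °C) to give the C12 tributylstannane F1. The primary silyl ether is removed with NH4F in MeOH to give the stannyl alcohol F2, which is oxidised with MnO2 to the stannyl enal F3. BF3·OEt2 at −78 °C under high dilution then promotes SE2' addition of C7 to the C6 aldehyde with shift of the olefin to C11=C12. The open transition state of Lewis-acid-promoted allylstannane additions favours the syn-type adduct whatever the allyl geometry, and the same allylic strain argument applies to C7, so 28 is expected.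

**Step 19.** Most likely to go wrong: poor or reversed facial selectivity, because the ring may fold so that the C8 silyloxy group no longer screens the α face of C1=C10. Fallback, setting out from 31 and coming back at 32: a two-step halohydrin route, which places the oxygen on the face opposite to the one the electrophile attacks. NBS in aqueous THF (NaHCO3) gives the bromohydrin F4, with water entering at tertiary C10 anti to the bromonium ion, and Cs2CO3 in MeCN closes it to 32. It is used if the direct oxidation prefers the α face.

**Step 14.** Most likely to go wrong: oligomerisation or elimination competing with closure of the strained thirteen-membered triene. Fallback, setting out from 19 and coming back at 25: the roles of the two termini are reversed, so that the unhindered C6 carries the leaving group. HF·pyridine removes the primary silyl ether of 19 to give the hydroxy ester F5; MsCl, LiCl and collidine give the C6 chloro ester F6; i-Bu2AlH at −78 °C gives the chloro alcohol F7, with C12–OH and C6–Cl. NaH in THF under high dilution, kept cold so that alkylation outruns silyl migration from C8, closes the O–C6 bond to 25.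

**Step 21.** Most likely to go wrong: slow acylation of the hindered C8 hydroxyl, during which the angelate isomerises to the tiglate or an oxirane is opened on heating. Fallback, setting out from 33 and coming back at 36: the (Z)-olefin of the ester is built on the molecule. Alcohol 33 is esterified (DCC, DMAP, CH2Cl2, 0 °C) with 2-[bis(2,2,2-trifluoroethoxy)phosphoryl]propanoic acid to give the C8 phosphonopropanoate F8. A Still–Gennari olefination with acetaldehyde (KN(SiMe3)2, 18-crown-6, THF, −78 °C) then gives the (Z)-2-methylbut-2-enoate 36.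

## Further compounds

F1 | step 15 | C12 tributylstannane from 22 | CCCC[Sn](CCCC)(CCCC)C/C(C)=C\[C@@H](O[Si](C)(C)C(C)(C)C)C/C(C)=C\CC/C(C)=C/CO[Si](C)(C)C(C)(C)C
F2 | step 15 | stannyl alcohol (C6–OH, C12–SnBu3) | CCCC[Sn](CCCC)(CCCC)C/C(C)=C\[C@@H](O[Si](C)(C)C(C)(C)C)C/C(C)=C\CC/C(C)=C/CO
F3 | step 15 | stannyl enal (C6 aldehyde, C12–SnBu3) | CCCC[Sn](CCCC)(CCCC)C/C(C)=C\[C@@H](O[Si](C)(C)C(C)(C)C)C/C(C)=C\CC/C(C)=C/C=O
F4 | step 19 | bromohydrin of 31 (C10–OH on the β face, C1–Br on the α face) | CC(C)(C)[Si](C)(C)O[C@H]1C[C@](C)(O)[C@@H](Br)CC[C@]2(C)O[C@H]2[C@H](OC(C)=O)[C@@H]1C(C)C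
F5 | step 14 | hydroxy ester (C6–OH, C12 methyl ester) | COC(=O)/C(C)=C\[C@@H](O[Si](C)(C)C(C)(C)C)C/C(C)=C\CC/C(C)=C/CO
F6 | step 14 | chloro ester (C6–Cl, C12 methyl ester) | COC(=O)/C(C)=C\[C@@H](O[Si](C)(C)C(C)(C)C)C/C(C)=C\CC/C(C)=C/CCl
F7 | step 14 | chloro alcohol (C6–Cl, C12–OH) | OC/C(C)=C\[C@@H](O[Si](C)(C)C(C)(C)C)C/C(C)=C\CC/C(C)=C/CCl
F8 | step 21 | C8 2-[bis(2,2,2-trifluoroethoxy)phosphoryl]propanoate of 33 (epimers at the phosphonate carbon) | CC(C(=O)O[C@H]1C[C@]2(C)O[C@@H]2CC[C@]2(C)O[C@H]2[C@H](OC(C)=O)[C@@H]1C(C)C)P(=O)(OCC(F)(F)F)OCC(F)(F)F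
A1 | alternative 1 | C2-phenylsulfonyl (1(10)Z,4E)-cyclodecadiene with C6–OPMB and C8–OTBS (C2 epimers) | CC(C)(C)[Si](C)(C)O[C@H]1C/C(C)=C\C(S(=O)(=O)c2ccccc2)C/C(C)=C/[C@H](OCc2ccc(OC)cc2)[C@@H]1C(C)C
A2 | alternative 2 | C6-silyloxy (1(10)Z,4E)-cyclodecadien-8-one | O=C1C/C(C)=C\CC/C(C)=C/[C@H](O[Si](C)(C)C(C)(C)C)[C@@H]1C(C)C
A3 | alternative 3 | C8-PMB (1(10)Z,4E)-cyclodecadien-6-ol | COc1ccc(CO[C@H]2C/C(C)=C\CC/C(C)=C/[C@H](O)[C@@H]2C(C)C)cc1
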